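Conventions: gibberellane numbering is used for every intermediate (ring A = C1–C5, C10; C18 = methyl on C4; C19 = lactone carbonyl; C6 carries the C7 carboxyl; C8 and C13 = bridgeheads; C14 = one-carbon bridge; C15–C16 = two-carbon bridge; C17 = methyl on C16). α is the face of ring B that carries the lactone oxygen, β the face of H5 and H9.

Assumption: the cinchona catalyst used in step 1 is the pseudoenantiomer that gives the (S)-adduct 3.

## Analysis of the target

The target is 16,17-dihydro-16-hydroxygibberellin A4. Ring A (C1–C5, C10) carries the γ-lactone bridge C4–C19(=O)–O–C10, ring B is the cyclopentane C5–C6–C8–C9–C10, and rings C and D form a bicyclo[3.2.1]octane with bridgeheads C8 and C13. There are nine stereocentres (C3, C4, C5, C6, C8, C9, C10, C13, C16); three are fully substituted, and C8 is an all-carbon quaternary centre shared by rings B, C and D. On ring A the lactone spans C4 and C10 on the α face, the C3 hydroxyl is axial, β and cis to the C18 methyl, and C6 sits on the lactone side of C5. On ring B the C7 carboxyl, H5 and H9 are β and H9 is syn to C15; at C16 the methyl is exo (towards C14) and the hydroxyl endo. The sensitive groups are the β-hydroxy lactone (retro-aldol epimerization of C3 in base), the tertiary C16 alcohol on a bicyclo[3.2.1]octane (ionization and Wagner–Meerwein shift in acid), the epimerizable C6, and, in any intermediate with a carbonyl on C11, the lactone oxygen on C10 as a β-leaving group. The hard part is the crowded C8–C9 junction and the bridged C/D system in the right relation to ring A. The strategy rests on reading the bicyclo[3.2.1]octane as the seven-membered ring C8–C9–C11–C12–C13–C16–C15 spanned by the single carbon C14, which is what a [4+3] cycloaddition of a cyclopentadiene (C8, C15, C16, C13, methylene C14) with a three-carbon oxyallyl unit (C9, C11, C12) delivers.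

## Retrosynthetic reasoning

Target 30 is first traced back to its protected form 28 (C3 silyl ether, C7 tert-butyl ester). Both groups are chosen to survive amide bases, organometallics and alkoxide, and both can be taken off without base (C3 retro-aldol) and without a protic acid strong enough to ionize C16.

The C16–C17 bond of 28 is cut to the 16-ketone 26 and the methyl donor 27. A ketone at C16 is exactly what an oxygenated diene leaves behind, and the bicyclic ketone has one open face (exo, C14 side), which is the face the methyl must enter.

Ketone 26 is traced through 25, 24 and 23 to the tetracyclic 11-ketone 22. The C11 oxygen is only the scar of the three-carbon unit; it is removed through the C11–C12 enol triflate, which creates no stereocentre and avoids any enolate at C9, β to the lactone oxygen. The enol silane of 22 is kept until then so that C11 and C16 are never two free ketones at once.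

In 22 the bonds C8–C9 and C12–C13 are cut together, which opens rings B and C and removes three stereocentres (C8, C9, C13). This leads to 20, a ring-A lactone that carries the chloromethyl ketone arm on C10 and the 3-silyloxycyclopentadiene on C6. No other pair of bonds removes the quaternary C8 and both bridgehead bonds in one operation from a monocyclic diene. The forward reaction has to add the oxyallyl unit to the diene face syn to C5 and in the extended mode.

The chloromethyl ketone of 20 is cut at C11–C12 to the Weinreb amide 18 and the one-carbon unit 19. It is made last because an α-chloroketone cannot be carried through the enolization that makes the dienol ether. 18 comes from enone 17 by regioselective O-silylation at C16, and 17 from acid 16. The amide is introduced only after the C6 enolate chemistry, because an acylating group on C11 would be attacked by that enolate.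

In 16 the C6–C8 bond is cut to the lactone acid 13 and the vinylogous ester 14; an ester enolate at C6 and a cyclopentenone synthon are the natural polarities. C6 is left uncontrolled here because it stays epimerizable until ring B exists.

In 13 the C9–C10 bond and the lactone C19–O bond are cut to ketone 10 and the two-carbon acid 11. Addition to the C10 ketone followed by lactonization onto the 1,3-diaxial C19 ester fixes C10, since only the adduct with oxygen cis to C19 can close.

Ketone 10 goes back through 9 to enone 7 and the bromoacetate 8 (C5–C6 bond). The C1=C2 double bond of 7 blocks the other α-position, and the C3 silyloxy group and the C4 methyl together direct the electrophile to the lactone side of C5.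

Enone 7 is traced through 6 and 5 to enone 4 (C10 oxidation, C3 reduction with C4 as the controlling centre). 4 is opened by an aldol (C1–C2) and a Michael (C4–C5) disconnection to the aldehyde 3 and then to the β-keto ester 1 and the enal 2. The single catalytic asymmetric step sets C4, from which all other centres follow.

## Alternatives that were turned down

Alternative 1: The C11–C12 bond is cut, as an alkene, in a compound that already holds rings A, B and D, with ring D spiro-attached at C8. In the forward sense (H2IMes)(PCy3)Cl2Ru=CHPh (second-generation Grubbs catalyst) joins vinyl groups on C9 and C13 and closes ring C as a bicyclo[3.2.1]oct-2-ene, giving A1; hydrogenation and ester cleavage follow.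
- For it: the key event is neutral, so the lactone, the free C3 hydroxyl and even the C16 tertiary alcohol can already be in place, and ring-closing metathesis is predictable. On mildness and late-stage risk it is stronger than the chosen route.
- Against it: the metathesis makes one bond and no stereocentre. The spiro quaternary C8, C9, C13 and C16 must all be set beforehand on a flexible spirocycle, with the two vinyl groups cis-diaxial across the incipient bridge, and the vinyl on C9 sits next to the allylic C10–O bond.
- Comparison: the chosen cycloaddition forms two bonds, two rings and three stereocentres at once from a monocyclic diene, which is what pays for its higher risk.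

Alternative 2: The C12–C13 bond is re-formed by a cationic 1,2-shift in a D-ring-rearranged gibberellin (C12 bonded to C16), reached from fermentation-derived gibberellic acid A3. In the forward sense, buffered solvolysis of the C13 exo-mesylate moves C12 from C16 back to C13 and the C16 cation loses a C17 proton, giving A2; the 16-ene must then be hydrated and the protecting groups removed.
- For it: every skeletal stereocentre comes from the natural product and the sequence is far shorter. On step economy it is clearly stronger than the chosen route.
- Against it: it is a partial synthesis that depends on a gibberellin already containing the whole ring system. The deoxygenation rests on two cationic rearrangements in which hydride shift, elimination towards C15 and solvent capture compete. The final Markovnikov hydration passes through the same C16 cation and does not secure the endo hydroxyl/exo methyl arrangement.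
- Comparison: the chosen route offers a de novo construction from simple materials, with C16 set by ketone addition from the open face.

Alternative 3: The C13–C16 bond is cut. In the forward sense [(Ph3P)CuH]6 (monovalent copper) delivers hydride to C14 of a C12 enone, and the resulting C13 copper enolate adds to a methyl ketone held on C8, closing ring D and giving A4.
- For it: the tertiary carbinol and its configuration arise in the ring-forming step through a chelated aldol, so no Grignard addition is needed, and the conditions are mild.
- Against it: rings A, B and C with the quaternary C8 and C9 must be built first. The aldol needs a cis-disposed enolate and ketone on a cyclohexanone already flanked by C8. The C12 carbonyl has to be removed afterwards next to a retro-aldol-prone β-hydroxy ketone.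
- Comparison: it also leaves an extra carbonyl to delete, but it closes one ring and one bond where the chosen step closes two of each. It is stronger at C16, which the chosen route handles by exo-face methyl addition.

Key step: step 13

## Route

Step 1
Reactants: 1 methyl 2-methyl-3-oxobutanoate; 2 acrolein
Product: 3 methyl (2S)-2-acetyl-2-methyl-5-oxopentanoate
Conditions: 9-O-(9-phenanthryl)cupreine or 9-O-(9-phenanthryl)cupreidine (10 mol %, whichever has the required handedness), CH2Cl2, −24 °C
Reagents that add atoms: none
Why: Bifunctional cinchona-catalysed Michael addition of an α-substituted β-keto ester to acrolein; the catalyst-bound enol is attacked on one face, which sets the quaternary C4, a centre that cannot epimerize later.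

Step 2
Reactants: 3 methyl (2S)-2-acetyl-2-methyl-5-oxopentanoate
Product: 4 methyl (1S)-1-methyl-2-oxocyclohex-3-ene-1-carboxylate
Conditions: TsOH·H2O (cat.), toluene, reflux, Dean–Stark
Reagents that add atoms: none
Why: Intramolecular aldol condensation; only the acetyl methyl can reach the aldehyde in a six-membered mode, and dehydration gives the conjugated enone (C3 ketone, C1=C2).

Step 3
Reactants: 4 methyl (1S)-1-methyl-2-oxocyclohex-3-ene-1-carboxylate
Product: 5 methyl (1S,2S)-2-hydroxy-1-methylcyclohex-3-ene-1-carboxylate
Conditions: Zn(BH4)2, Et2O, −20 °C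
Reagents that add atoms: none
Why: Chelation-controlled 1,2-reduction of the β-keto ester; zinc holds the ester coplanar with the ketone, the C4 methyl is then pseudoaxial and hydride enters anti to it, which should place the C3 hydroxyl cis to the methyl and trans to the ester.

Step 4
Reactants: 5 methyl (1S,2S)-2-hydroxy-1-methylcyclohex-3-ene-1-carboxylate
Product: 6 methyl (1S,2S)-2-(tert-butyldimethylsilyloxy)-1-methylcyclohex-3-ene-1-carboxylate
Conditions: TBSOTf, 2,6-lutidine, CH2Cl2, 0 °C
Reagents that add atoms: tert-butyldimethylsilyl trifluoromethanesulfonate, CC(C)(C)[Si](C)(C)OS(=O)(=O)C(F)(F)F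
Why: Silylation of a hindered secondary alcohol with the silyl triflate; the silyl ether blocks retro-aldol chemistry at C3 and later shields the β face at C5.

Step 5
Reactants: 6 methyl (1S,2S)-2-(tert-butyldimethylsilyloxy)-1-methylcyclohex-3-ene-1-carboxylate
Product: 7 methyl (1S,6S)-6-(tert-butyldimethylsilyloxy)-1-methyl-3-oxocyclohex-4-ene-1-carboxylate
Conditions: Rh2(cap)4 (dirhodium tetracaprolactamate, 1 mol %), t-BuOOH, CH2Cl2, rt
Reagents that add atoms: tert-butyl hydroperoxide, CC(C)(C)OO
Why: Catalytic allylic C–H oxidation; C10 is the only allylic methylene, so the C10 ketone forms with the C1=C2 bond in conjugation and C5 becomes the only enolizable position.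

Step 6
Reactants: 7 methyl (1S,6S)-6-(tert-butyldimethylsilyloxy)-1-methyl-3-oxocyclohex-4-ene-1-carboxylate; 8 tert-butyl bromoacetate
Product: 9 methyl (1S,2R,6S)-2-(2-tert-butoxy-2-oxoethyl)-6-(tert-butyldimethylsilyloxy)-1-methyl-3-oxocyclohex-4-ene-1-carboxylate
Conditions: LiN(iPr)2 (LDA), THF, −78 °C; 8, DMPU, −78 → −40 °C
Reagents that add atoms: none
Why: Alkylation of the kinetic cross-conjugated enolate; the electrophile should enter C5 anti to the pseudoaxial C4 methyl and to the C3 silyloxy group, i.e. cis to the C19 ester, which sets C5.

Step 7
Reactants: 9 methyl (1S,2R,6S)-2-(2-tert-butoxy-2-oxoethyl)-6-(tert-butyldimethylsilyloxy)-1-methyl-3-oxocyclohex-4-ene-1-carboxylate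
Product: 10 methyl (1S,2R,6S)-2-(2-tert-butoxy-2-oxoethyl)-6-(tert-butyldimethylsilyloxy)-1-methyl-3-oxocyclohexane-1-carboxylate
Conditions: H2 (1 atm), Pd/C, EtOAc, rt
Reagents that add atoms: none
Why: Heterogeneous hydrogenation of the enone C=C; no stereocentre is formed and the neutral medium leaves the epimerizable C5 untouched.

Step 8
Reactants: 10 methyl (1S,2R,6S)-2-(2-tert-butoxy-2-oxoethyl)-6-(tert-butyldimethylsilyloxy)-1-methyl-3-oxocyclohexane-1-carboxylate; 11 acetic acid
Product: 13 ring-A lactone acid, via hydroxy acid adduct 12 (not isolated)
Conditions: 11, LDA (2.1 equiv), THF, 0 °C; add 10, −78 → 0 °C; then 1 M HCl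
Reagents that add atoms: none
Why: Addition of dilithioacetate to the ketone, then lactonization of the tertiary alkoxide onto the 1,3-diaxial methyl ester; attack anti to the axial C19 ester puts the C10 oxygen cis to C19, and only that adduct can close the γ-lactone, which sets C10. The tert-butyl ester is too hindered to compete for the alkoxide.

Step 9
Reactants: 13 ring-A lactone acid; 14 3-ethoxycyclopent-2-en-1-one
Product: 16 cyclopentenone acid, via carbinol adduct 15 (not isolated)
Conditions: LDA (2.2 equiv), THF, −78 °C; 14, −78 → −40 °C; then 1 M HCl, THF, 0 °C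
Reagents that add atoms: water, O
Why: 1,2-Addition of the C6 ester enolate (the carboxylate is inert) to the vinylogous ester, then acid hydrolysis and dehydration (Stork–Danheiser sequence) give the 3-substituted cyclopentenone. C6 forms without control and stays labile as a vinylogous β-keto ester; it is fixed only in step 13.

Step 10
Reactants: 16 cyclopentenone acid
Product: 17 cyclopentenone Weinreb amide
Conditions: 1,1'-carbonyldiimidazole, THF, rt; then MeNH(OMe)·HCl, rt
Reagents that add atoms: N,O-dimethylhydroxylamine hydrochloride, CNOC.Cl
Why: Acyl imidazolide formation and aminolysis under near-neutral conditions; the amide is made only now because an acylating group on C11 would have been attacked by the C6 enolate of step 9 in a five-membered closure.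

Step 11
Reactants: 17 cyclopentenone Weinreb amide
Product: 18 silyloxycyclopentadiene Weinreb amide
Conditions: LDA (1.1 equiv), THF, −78 °C; TIPSOTf, −78 °C
Reagents that add atoms: triisopropylsilyl trifluoromethanesulfonate, CC(C)[Si](C(C)C)(C(C)C)OS(=O)(=O)C(F)(F)F
Why: Kinetic α'-deprotonation at the unhindered C13 methylene and O-silylation give the cross-conjugated diene C8=C15–C16(OSi)=C13; the hindered C6 methine, though more acidic, should not compete at −78 °C. Triisopropylsilyl is chosen so that the dienol ether survives alkoxide in step 13.

Step 12
Reactants: 18 silyloxycyclopentadiene Weinreb amide; 19 chloroiodomethane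
Product: 20 chloromethyl ketone (cycloaddition precursor)
Conditions: 19, MeLi·LiBr, THF, −78 °C; AcOH quench
Reagents that add atoms: none
Why: Chloromethyllithium, made by iodine–lithium exchange in the presence of the substrate, adds once to the Weinreb amide and the chelated adduct gives the chloromethyl ketone on quench. Doing this last means the α-chloroketone never meets an enolization step.

Step 13
Reactants: 20 chloromethyl ketone (cycloaddition precursor)
Product: 22 tetracyclic 11-ketone with C15=C16 enol silane, via oxyallyl cation 21 (not isolated)
Conditions: NaOCH2CF3 (1.5 equiv), CF3CH2OH (0.005 M), 0 °C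
Reagents that add atoms: none
Why: Trifluoroethoxide removes a C9 proton reversibly, and in the ionizing solvent the C9 enolate loses chloride from C12 to give the sodium oxyallyl species 21 (C10 cis to oxygen), which the tethered 2-silyloxydiene traps before Favorskii closure. The closest known reaction type is the Föhlisch [4+3] cycloaddition of α-chloroketones with cyclopentadienes and furans in NaOCH2CF3/CF3CH2OH, including its intramolecular variants. Bond formation is concerted but asynchronous: C12–C13 (enol ether β-carbon to the unsubstituted cation terminus) runs ahead, C9–C8 closes ring B in a 5-exo-trig sense (C8=C15 stays outside the five-membered ring), and the same event closes the six-membered ring C as part of the seven-membered ring C8–C9–C11–C12–C13–C16–C15 bridged by C14; a separate C12–C13-first step would need a nine-membered ring and is not invoked. C8 and C13 are set together by the diene face: the oxyallyl unit can only reach the face syn to C5, and allylic strain puts the C6 ester next to H15 and H6 next to the C14 methylene, so C15 ends syn and C14 anti to the ester. C9 is set by the approach mode: the tether holds C10 under C6, so the extended arrangement (C11–O under C14, away from C15=C16) gives H9 syn to C15, while the compact arrangement would give the C9 epimer; the extended mode should be preferred because the solvated oxyallyl oxygen avoids the bulky C16 silyloxy group and can share sodium with the lactone oxygen on that face. C6 is α to the ester and attached to the diene, so it exchanges under the alkoxide at least as fast as C9 and is drawn through the transition state that keeps the ester trans to C4. The step needs diene-face selectivity, the extended mode and survival of the enol silane and the lactone; high dilution, 0 °C and the triisopropylsilyl group are chosen for that.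

Step 14
Reactants: 22 tetracyclic 11-ketone with C15=C16 enol silane
Product: 23 C11–C12 enol triflate
Conditions: KN(SiMe3)2, THF, −78 °C; PhNTf2
Reagents that add atoms: N-phenylbis(trifluoromethanesulfonimide), O=S(=O)(N(c1ccccc1)S(=O)(=O)C(F)(F)F)C(F)(F)F
Why: Kinetic enolization goes towards C12, because H9 is hindered and equatorial (poor overlap) and a C9 enolate would be β to the lactone oxygen; trapping gives the enol triflate without a new stereocentre.

Step 15
Reactants: 23 C11–C12 enol triflate
Product: 24 11-ene with C15=C16 enol silane
Conditions: Pd(OAc)2, PPh3, HCO2H, Bu3N, DMF, 60 °C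
Reagents that add atoms: none
Why: Palladium-catalysed formate reduction of an enol triflate (oxidative addition, hydride transfer, reductive elimination) replaces the triflate by hydrogen; the amine-buffered medium spares the enol silane.

Step 16
Reactants: 24 11-ene with C15=C16 enol silane
Product: 25 11-en-16-one
Conditions: Bu4NF, AcOH, THF, 0 °C
Reagents that add atoms: none
Why: Buffered fluoride cleaves the silyl enol ether much faster than the hindered secondary silyl ether on C3; protonation at C15 unveils the C16 ketone.

Step 17
Reactants: 25 11-en-16-one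
Product: 26 16-ketone
Conditions: H2 (1 atm), Pd/C, EtOAc, rt
Reagents that add atoms: none
Why: Hydrogenation of the strained cis-disubstituted C11=C12 bond turns C11 and C12 into methylenes and completes the removal of the C11 oxygen; no stereocentre is formed.

Step 18
Reactants: 26 16-ketone; 27 methylmagnesium bromide
Product: 28 protected target (16-hydroxy-16-methyl)
Conditions: 27, CeCl3, THF, −78 °C
Reagents that add atoms: none
Why: Organocerium addition to a hindered, enolizable ketone; the reagent attacks the bicyclo[3.2.1]octan-6-one from the exo face (C14 side) because the endo face is covered by the axial hydrogen on C11, which sets C16 with methyl exo and hydroxyl endo.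

Step 19
Reactants: 28 protected target (16-hydroxy-16-methyl)
Product: 30 16,17-dihydro-16-hydroxygibberellin A4 (target), via bis(trimethylsilyl) derivative 29 (not isolated)
Conditions: TMSOTf, 2,6-lutidine, CH2Cl2, 0 °C → rt; then 48% aq. HF, MeCN, 0 °C → rt
Reagents that add atoms: none
Why: Silyl triflate with lutidine converts the tert-butyl ester into the silyl ester (loss of isobutene) under non-protic conditions while the tertiary alcohol is only silylated, so no C16 cation forms. Aqueous HF then removes the silyl ester and both silyl ethers without base, which avoids retro-aldol epimerization at C3.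

## Compound list

1 | methyl 2-methyl-3-oxobutanoate | CC(=O)C(C)C(=O)OC | starting material
2 | acrolein (prop-2-enal) | C=CC=O | starting material
3 | methyl (2S)-2-acetyl-2-methyl-5-oxopentanoate | C[C@@](CCC=O)(C(=O)OC)C(C)=O | intermediate
4 | methyl (1S)-1-methyl-2-oxocyclohex-3-ene-1-carboxylate | C[C@@]1(C(=O)OC)C(=O)C=CCC1 | intermediate
5 | methyl (1S,2S)-2-hydroxy-1-methylcyclohex-3-ene-1-carboxylate (hydroxyl cis to methyl) | C[C@@]1(C(=O)OC)[C@@H](O)C=CCC1 | intermediate
6 | methyl (1S,2S)-2-(tert-butyldimethylsilyloxy)-1-methylcyclohex-3-ene-1-carboxylate | C[C@@]1(C(=O)OC)[C@@H](O[Si](C)(C)C(C)(C)C)C=CCC1 | intermediate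
7 | methyl (1S,6S)-6-(tert-butyldimethylsilyloxy)-1-methyl-3-oxocyclohex-4-ene-1-carboxylate | C[C@@]1(C(=O)OC)[C@@H](O[Si](C)(C)C(C)(C)C)C=CC(=O)C1 | intermediate
8 | tert-butyl bromoacetate | CC(C)(C)OC(=O)CBr | starting material
9 | methyl (1S,2R,6S)-2-(2-tert-butoxy-2-oxoethyl)-6-(tert-butyldimethylsilyloxy)-1-methyl-3-oxocyclohex-4-ene-1-carboxylate (side chain cis to the methyl ester, trans to methyl and silyloxy) | C[C@@]1(C(=O)OC)[C@@H](O[Si](C)(C)C(C)(C)C)C=CC(=O)[C@@H]1CC(=O)OC(C)(C)C | intermediate
10 | methyl (1S,2R,6S)-2-(2-tert-butoxy-2-oxoethyl)-6-(tert-butyldimethylsilyloxy)-1-methyl-3-oxocyclohexane-1-carboxylate | C[C@@]1(C(=O)OC)[C@@H](O[Si](C)(C)C(C)(C)C)CCC(=O)[C@@H]1CC(=O)OC(C)(C)C | intermediate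
11 | acetic acid | CC(=O)O | starting material
12 | hydroxy acid adduct: 10 with the C10 ketone replaced by C10(OH)(CH2CO2H), hydroxyl cis to the methyl ester | C[C@@]1(C(=O)OC)[C@@H](O[Si](C)(C)C(C)(C)C)CC[C@@](O)(CC(=O)O)[C@@H]1CC(=O)OC(C)(C)C | intermediate (not isolated)
13 | ring-A lactone acid: 6-oxabicyclo[3.2.1]octan-7-one core (C4 methyl, 19,10-lactone on the α face), 3β-silyloxy cis to the methyl, CH2CO2H on C10, CH2CO2tBu on C5 on the lactone side (H5 β) | C[C@@]12C(=O)O[C@](CC[C@@H]1O[Si](C)(C)C(C)(C)C)(CC(=O)O)[C@@H]2CC(=O)OC(C)(C)C | intermediate
14 | 3-ethoxycyclopent-2-en-1-one | CCOC1=CC(=O)CC1 | starting material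
15 | carbinol adduct: 13 with C6 bonded to C1 of 3-ethoxycyclopent-2-en-1-ol (carbinol centre uncontrolled, lost in the same flask) | C[C@@]12C(=O)O[C@](CC[C@@H]1O[Si](C)(C)C(C)(C)C)(CC(=O)O)[C@@H]2[C@H](C(=O)OC(C)(C)C)C1(O)C=C(OCC)CC1 | intermediate (not isolated)
16 | cyclopentenone acid: 13 with a 3-oxocyclopent-1-en-1-yl group on C6 (C6 epimers interconvert; drawn with the C6 configuration of the target) | C[C@@]12C(=O)O[C@](CC[C@@H]1O[Si](C)(C)C(C)(C)C)(CC(=O)O)[C@@H]2[C@H](C(=O)OC(C)(C)C)C1=CC(=O)CC1 | intermediate
17 | cyclopentenone Weinreb amide: 16 with CH2C(=O)N(OMe)Me on C10 | C[C@@]12C(=O)O[C@](CC[C@@H]1O[Si](C)(C)C(C)(C)C)(CC(=O)N(C)OC)[C@@H]2[C@H](C(=O)OC(C)(C)C)C1=CC(=O)CC1 | intermediate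
18 | silyloxycyclopentadiene Weinreb amide: 17 with the enone converted into the 3-(triisopropylsilyloxy)cyclopenta-1,3-dien-1-yl group (C8=C15, C16(OSi)=C13, C14 methylene) | C[C@@]12C(=O)O[C@](CC[C@@H]1O[Si](C)(C)C(C)(C)C)(CC(=O)N(C)OC)[C@@H]2[C@H](C(=O)OC(C)(C)C)C1=CC(O[Si](C(C)C)(C(C)C)C(C)C)=CC1 | intermediate
19 | chloroiodomethane | ClCI | starting material
20 | cycloaddition precursor: ring-A lactone with CH2C(=O)CH2Cl on C10 and, on C5, CH(CO2tBu) bearing the 3-(triisopropylsilyloxy)cyclopenta-1,3-dien-1-yl group | C[C@@]12C(=O)O[C@](CC[C@@H]1O[Si](C)(C)C(C)(C)C)(CC(=O)CCl)[C@@H]2[C@H](C(=O)OC(C)(C)C)C1=CC(O[Si](C(C)C)(C(C)C)C(C)C)=CC1 | intermediate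
21 | oxyallyl cation (zwitterion form, C10 cis to oxygen) derived from 20 by loss of HCl | C[C@@]12C(=O)O[C@](CC[C@@H]1O[Si](C)(C)C(C)(C)C)(/C=C(\[O-])[CH2+])[C@@H]2[C@H](C(=O)OC(C)(C)C)C1=CC(O[Si](C(C)C)(C(C)C)C(C)C)=CC1 | intermediate (not isolated)
22 | tetracyclic 11-ketone: gibberellane skeleton with 19,10-lactone, 3β-OTBS, 7-tert-butyl ester (β), 11-oxo, H9 β, C15=C16 enol triisopropylsilyl ether | C[C@@]12C(=O)O[C@]3(CC[C@@H]1O[Si](C)(C)C(C)(C)C)[C@@H]1C(=O)C[C@@H]4C[C@]1(C=C4O[Si](C(C)C)(C(C)C)C(C)C)[C@@H](C(=O)OC(C)(C)C)[C@@H]32 | intermediate
23 | enol triflate: 22 with C11(OTf)=C12 in place of the ketone | C[C@@]12C(=O)O[C@]3(CC[C@@H]1O[Si](C)(C)C(C)(C)C)[C@@H]1C(OS(=O)(=O)C(F)(F)F)=C[C@@H]4C[C@]1(C=C4O[Si](C(C)C)(C(C)C)C(C)C)[C@@H](C(=O)OC(C)(C)C)[C@@H]32 | intermediate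
24 | 11-ene: 23 with H in place of the triflate (C11=C12 and C15=C16 enol silane) | C[C@@]12C(=O)O[C@]3(CC[C@@H]1O[Si](C)(C)C(C)(C)C)[C@@H]1C=C[C@@H]4C[C@]1(C=C4O[Si](C(C)C)(C(C)C)C(C)C)[C@@H](C(=O)OC(C)(C)C)[C@@H]32 | intermediate
25 | 11-en-16-one: 24 with the enol silane hydrolysed to the C16 ketone (C15 methylene) | C[C@@]12C(=O)O[C@]3(CC[C@@H]1O[Si](C)(C)C(C)(C)C)[C@@H]1C=C[C@@H]4C[C@]1(CC4=O)[C@@H](C(=O)OC(C)(C)C)[C@@H]32 | intermediate
26 | 16-ketone: 17-nor-16-oxo skeleton of the target with 3β-OTBS and 7-tert-butyl ester | C[C@@]12C(=O)O[C@]3(CC[C@@H]1O[Si](C)(C)C(C)(C)C)[C@@H]1CC[C@@H]4C[C@]1(CC4=O)[C@@H](C(=O)OC(C)(C)C)[C@@H]32 | intermediate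
27 | methylmagnesium bromide | C[Mg]Br | starting material
28 | protected target: 3β-OTBS, 7-tert-butyl ester, 16-hydroxy (endo) 16-methyl (exo) | C[C@@]12C(=O)O[C@]3(CC[C@@H]1O[Si](C)(C)C(C)(C)C)[C@@H]1CC[C@@H]4C[C@]1(C[C@]4(C)O)[C@@H](C(=O)OC(C)(C)C)[C@@H]32 | intermediate
29 | bis(trimethylsilyl) derivative: 28 with the tert-butyl ester replaced by the trimethylsilyl ester and the C16 hydroxyl silylated | C[C@@]12C(=O)O[C@]3(CC[C@@H]1O[Si](C)(C)C(C)(C)C)[C@@H]1CC[C@@H]4C[C@]1(C[C@]4(C)O[Si](C)(C)C)[C@@H](C(=O)O[Si](C)(C)C)[C@@H]32 | intermediate (not isolated)
30 | 16,17-dihydro-16-hydroxygibberellin A4 (CNP0343121.3) | C[C@@]12C(=O)O[C@]3(CC[C@@H]1O)[C@@H]1CC[C@@H]4C[C@]1(C[C@]4(C)O)[C@@H](C(=O)O)[C@@H]32 | target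

## Step count and least certain steps

Total step count: 19. Longest linear sequence: 19 steps (the route is linear from 1 and 2; 8, 11, 14, 19 and 27 are purchased).

Step 13 (key step). Three things are most likely to go wrong.
- The C9 enolate is β to the lactone oxygen and may expel the C19 carboxylate instead of ionizing chloride. Re-addition of the carboxylate regenerates the same enolate, so this drains rate more than material, but it can dominate.
- The oxyallyl unit may approach in the compact mode, which gives the C9 epimer. The preference for the extended mode rests only on the steric and sodium-sharing argument given in the step.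
- The dienol ether may suffer alcoholysis or 1,5-hydrogen shift before it cyclizes.

Fallback: remove the silyl group from the diene and introduce the C16 oxygen after the cycloaddition. This keeps the best-precedented diene class for these conditions and takes away the third problem; it does not remove the first two.
- Setting out from 17, reduction with NaBH4/CeCl3 would give the cyclopentenol F1, and dehydration with the Burgess reagent the unsubstituted cyclopentadiene F2 (its hydrogen-shift isomers equilibrate).
- Chloromethyllithium as in step 12 would give the chloromethyl ketone F3, and NaOCH2CF3 in CF3CH2OH the 11-oxo-15-ene cycloadduct F4.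
- The C11 carbonyl would be removed through the tosylhydrazone F5 (TsNHNH2) and catecholborane/NaOAc to give the 15-ene F6.
- Hydroboration with 9-BBN, directed to C16 and the exo face by the quaternary C8, and NaBO3 oxidation would give the 16-alcohol F7, which Dess–Martin periodinane oxidizes to 26, where the route is rejoined.

Step 11. Proton removal may occur at C6 (α to the ester and vinylogous to the ketone) instead of C13, giving the exocyclic dienol ether; proton transfer between the two enolates would have the same effect. Fallback: remove both protons and silylate both oxygens. From 17, LDA (2.2 equiv) followed by TIPSOTf (2.2 equiv) would give the bis-silyl compound F8 (silyl ketene acetal at C6=C7 and dienol ether in the ring). Buffered water (pH 7, THF) hydrolyses only the ketene acetal and returns 18. This is the Weiler-dianion and Chan-diene logic applied to the vinylogous β-keto ester.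

Step 9. Proton transfer from the α'-position of 14 to the hindered C6 enolate may outrun 1,2-addition, returning 13. Fallback: make the C6–C8 bond by cross-coupling. From 13, the lithium enolate (LDA, 2.2 equiv) is transmetalated with ZnCl2 and coupled with 3-bromocyclopent-2-en-1-one under Pd2(dba)3/P(t-Bu)3 (α-alkenylation of a zinc ester enolate), which gives 16 directly.

Step 6. Facial selectivity at C5 may be poor, or alkylation at the neopentyl C5 may be slow enough for enolate equilibration and O-alkylation to compete. Fallback: deliver the acetate unit as a carbene. From 7, LDA/Me3SiCl would give the trimethylsilyl dienol ether F9. Cu(acac)2-catalysed cyclopropanation with tert-butyl diazoacetate at the electron-rich C5=C10 bond, from the face anti to the C3 silyloxy group, would give the siloxycyclopropane ester F10. Fluoride (Bu4NF/AcOH) opens it to the γ-keto ester 9 with the C5–C6 bond already in place.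

Step 3. Hydride delivery may follow the non-chelated conformer (ester pseudoaxial), which would give the C3 epimer and misdirect step 6. Fallback: switch from substrate control to reagent control. From 4, (R)-2-methyl-CBS-oxazaborolidine with catecholborane (toluene, −78 °C) should give 5, on the model that the quaternary C4 side acts as the large group.

## Further compounds

F1 | step 13 | cyclopentenol: 17 with the ring ketone reduced to the allylic alcohol (carbinol centre uncontrolled) | C[C@@]12C(=O)O[C@](CC[C@@H]1O[Si](C)(C)C(C)(C)C)(CC(=O)N(C)OC)[C@@H]2[C@H](C(=O)OC(C)(C)C)C1=CC(O)CC1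
F2 | step 13 | cyclopentadiene Weinreb amide: cyclopenta-1,3-dien-1-yl group on C6 | C[C@@]12C(=O)O[C@](CC[C@@H]1O[Si](C)(C)C(C)(C)C)(CC(=O)N(C)OC)[C@@H]2[C@H](C(=O)OC(C)(C)C)C1=CC=CC1
F3 | step 13 | chloromethyl ketone with unsubstituted cyclopentadiene | C[C@@]12C(=O)O[C@](CC[C@@H]1O[Si](C)(C)C(C)(C)C)(CC(=O)CCl)[C@@H]2[C@H](C(=O)OC(C)(C)C)C1=CC=CC1
F4 | step 13 | 11-oxo-15-ene cycloadduct | C[C@@]12C(=O)O[C@]3(CC[C@@H]1O[Si](C)(C)C(C)(C)C)[C@@H]1C(=O)C[C@@H]4C[C@]1(C=C4)[C@@H](C(=O)OC(C)(C)C)[C@@H]32
F5 | step 13 | C11 tosylhydrazone of the 11-oxo-15-ene cycloadduct | C[C@@]12C(=O)O[C@]3(CC[C@@H]1O[Si](C)(C)C(C)(C)C)[C@@H]1C(=NNS(=O)(=O)c5ccc(C)cc5)C[C@@H]4C[C@]1(C=C4)[C@@H](C(=O)OC(C)(C)C)[C@@H]32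
F6 | step 13 | 11-deoxy-15-ene | C[C@@]12C(=O)O[C@]3(CC[C@@H]1O[Si](C)(C)C(C)(C)C)[C@@H]1CC[C@@H]4C[C@]1(C=C4)[C@@H](C(=O)OC(C)(C)C)[C@@H]32
F7 | step 13 | 16-alcohol (exo hydroxyl expected; centre removed on oxidation) | C[C@@]12C(=O)O[C@]3(CC[C@@H]1O[Si](C)(C)C(C)(C)C)[C@@H]1CC[C@@H]4C[C@]1(CC4O)[C@@H](C(=O)OC(C)(C)C)[C@@H]32
F8 | step 11 | bis-silyl compound: triisopropylsilyl ketene acetal at C6=C7 and triisopropylsilyl dienol ether in the five-membered ring | C[C@@]12C(=O)O[C@](CC[C@@H]1O[Si](C)(C)C(C)(C)C)(CC(=O)N(C)OC)[C@@H]2C(=C(OC(C)(C)C)O[Si](C(C)C)(C(C)C)C(C)C)C1=CC(O[Si](C(C)C)(C(C)C)C(C)C)=CC1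
F0 | step 9 | none | none
F9 | step 6 | trimethylsilyl dienol ether of 7 (C5=C10 enol ether, C1=C2 retained) | C[C@@]1(C(=O)OC)[C@@H](O[Si](C)(C)C(C)(C)C)C=CC(O[Si](C)(C)C)=C1
F10 | step 6 | siloxycyclopropane ester: cyclopropane over C5–C10 carrying the tert-butyl ester on C6 (ester orientation uncontrolled) | C[C@@]1(C(=O)OC)[C@@H](O[Si](C)(C)C(C)(C)C)C=C[C@]2(O[Si](C)(C)C)C(C(=O)OC(C)(C)C)[C@H]12
F0 | step 3 | none | none
A1 | alternative 1 | 11-ene of the target methyl ester | C[C@@]12C(=O)O[C@]3(CC[C@@H]1O)[C@@H]1C=C[C@@H]4C[C@]1(C[C@]4(C)O)[C@@H](C(=O)OC)[C@@H]32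
A2 | alternative 2 | 13-deoxy 16-ene, 3-acetate 7-methyl ester (gibberellin A4 methyl ester 3-acetate) | C[C@@]12C(=O)O[C@]3(CC[C@@H]1OC(C)=O)[C@@H]1CC[C@@H]4C[C@]1(CC4=C)[C@@H](C(=O)OC)[C@@H]32
A3 | alternative 2 | gibberellic acid (gibberellin A3) | C[C@@]12C(=O)O[C@]3(C=C[C@@H]1O)[C@@H]1CC[C@]4(O)C[C@]1(CC4=C)[C@@H](C(=O)O)[C@@H]32
A4 | alternative 3 | 12-oxo derivative of the target 3-silyl ether methyl ester | C[C@@]12C(=O)O[C@]3(CC[C@@H]1O[Si](C)(C)C(C)(C)C)[C@@H]1CC(=O)[C@@H]4C[C@]1(C[C@]4(C)O)[C@@H](C(=O)OC)[C@@H]32
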